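**The pitfall.** Don't take a flat D column for a finished flask. In violet, D goes from 44.4% to 43.3% while Q climbs from 6.9% to 8.2%. You have to choose the next charge of G, and grey, charged with more G, reads 16.3% of Q at 20.0 h against violet's 8.2%.

the same everywhere: X 0.80 M

| run | G | remark | time |
|---|---|---|---|
| violet | 1.5 M | run made earlier |  |
| grey | 2.1 M | run made earlier |  |
| Saturday's | 1.20 M |  | 20 h |
| Friday's | 1.60 M |  | 20 h |

| run | time / h | Q / % | L / % | X / % | D / % |
|---|---|---|---|---|---|
| violet | 5.00 | 0.9 | 12.9 | 7.1 | 32.2 |
| violet | 10.0 | 4.1 | 4.4 | 2.5 | 42.0 |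
| violet | 15.0 | 6.9 | 1.2 | 0.1 | 44.4 |
| violet | 20.0 | 8.2 | 1.0 | 1.0 | 43.3 |
| grey | 5.00 | 3.6 | 8.2 | 3.9 | 45.0 |
| grey | 10.0 | 7.0 | 2.4 | 0.2 | 49.5 |
| grey | 15.0 | 12.0 | 1.0 | 0.3 | 47.4 |
| grey | 20.0 | 16.3 | 0.2 | 0 | 44.6 |

(standard deviation of a reading: 0.5 percentage points)

* which of these there is most of at the end, counted by the X in it, Saturday's (D / X / Q / L)
* which of these there is most of at the end, counted by the X in it, Friday's (D / X / Q / L)
* final amount of the leader among these, as a percentage of the X charged, in Saturday's
* final amount of the leader among these, as a percentage of the X charged, in Friday's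



**The leak constant.** Take Q as formed from D and G, an assumption the runs can test, and replace each curve by its mean. In grey, Q gains 13 percentage points between 5.00 h and 20.0 h. Grey's mean D is 46.6%, and its mean free [G], the charge less what L, D and Q hold, is 1.10 M. Dividing the hourly gain by both gives 0.0166 M⁻¹ h⁻¹. This reading, with the scatter of grey's readings in it, is the leak constant, the fraction of D passing to Q per hour per M of free G; at a given [G] the leak is then pseudo-first-order.

To check the mean's error, take violet, with mean D 40.5% and mean [G] 0.693 M. The constant gives 7 points of Q, against 7.3 points read, with a scatter of 0.5 points on each reading.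

**The decision.** Interpolated for Friday's, mean [G] is 0.760 M. With violet's mean D, my own reckoning puts Friday's leak between 5.00 h and 20.0 h near 7.7 points. The forecast has D leading Saturday's at 41% and D leading Friday's at 43.5%, on the ground that the listed species total near 53% in violet and near 61% in grey, and “More G reduces this loss”. That puts Friday's 2.5 points ahead despite the leak, so I would charge 1.60 M.

**The result.** D leads at 39.5% in Saturday's and 43.7% in Friday's, and the unseen J holds 52.8% and 45.8% of the X charged.

    X + G → L (k = 0.00500 M⁻¹ min⁻¹)
    G + L → D (k = 0.00670 M⁻¹ min⁻¹)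
    G + D → Q (k = 2.80 × 10⁻⁴ M⁻¹ min⁻¹)
    2 X → J (k = 0.00880 M⁻¹ min⁻¹)

With the means of Friday's [G] and D at 10.0 h and 20 h, the leak constant gives 5.2 points of Q; the flask gains 5.2 points.

**Two days.** Read Friday's flask at 2.0 d instead. Holding [G] at its 20 h value, the leak constant leaves 32.2% as D; the computed flask holds 33.4%.

(The data were generated by integration for substances that don't exist; the scatter is artificial.)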